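## Analysis of the target

The target, 7-methoxy-3-(5-methoxy-2,2-dimethyl-2H-chromen-6-yl)-4H-chromen-4-one, is an isoflavone. Ring A (methoxyl on C7) and ring C (O1, C2–H, C3, C4=O) form the chromone, and C3 carries ring B through the C3–C1' bond. Ring B is fused across C3'–C4' to ring D, a 2,2-dimethyl-2H-pyran (O1'' on C4', C2''Me2, C3''=C4'', C4'' on C3'), and bears a methoxyl on C2'. There is no stereocentre, so the synthesis is a problem of regiochemistry and functional-group tolerance only. The sensitive sites are the C3''=C4'' bond, an electron-rich styrene that strong acids, Lewis acids, electrophilic oxidants and hydrogenation catalysts attack, and C2 of the chromone, which hard nucleophiles attack with ring opening. The difficulty is ring B: C1' to C4' are four contiguous substituted carbons, and the pyran has to be annulated towards the crowded C3' and not towards the open C5', the choice every phenol-based chromene synthesis must make. In addition, ring C has to be assembled without the strong Lewis acids or oxidative rearrangements of classical isoflavone chemistry. The strategy rests on the sequence C2'(OMe)–C3'(–C4'')–C4'(–O1''): an aryl C–C bond and an aryl C–O bond on neighbouring carbons, with the carbon next to a methoxyl, is the pattern left when a carbonyl group adds across the C3'–C4' triple bond of a 3-methoxybenzyne. C1' then needs only a masked aldehyde, whose carbon becomes C3.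

## Retrosynthetic reasoning

Ring C is opened first, at O1–C8a and at C3–C4. Cutting O1–C8a as an intramolecular aromatic substitution leads from 25 to the hydroxymethylene ketone 24 and, one hydrolysis further back, to enaminone 23. Cutting C3–C4 of 23 as an enamine acylation gives enamine 22 and acid chloride 21. These cuts are chosen because ring A then arrives as one purchasable unit that holds both the C4 carbonyl and, as its fluorine, the acceptor site for O1. Everything is done with amines, carbonate and dilute acid, which the chromene tolerates. A biaryl-type cut at C3–C1' was not used because the aryne precursor is made with an alkyllithium, which a ring halogen on C1' would not survive.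

Enamine 22 comes from arylacetaldehyde 19 and amine 20. Aldehyde 19 is the hydrolysis product of enol ether 18, which is disconnected at its C=C bond to aldehyde 15 and phosphonium salt 16. This one-carbon homologation turns the aldehyde carbon of 15 into C3 and adds C2, so ring B needs nothing more elaborate on C1' than a formyl group.

Aldehyde 15 is unmasked from dioxolane 14. The acetal is needed because a free aldehyde on ring B would itself react with an aryne.

The key disconnection removes ring D from 14 by cutting C4'–O1'', C3'–C4'' and O1''–C2''. This returns the silyl triflate 9 and enal 10, by way of aryne 11, benzoxete 12 and ortho-quinone methide 13. The cut is made here because the C2' methoxyl that the target needs anyway decides which aryne carbon receives oxygen. The C3' versus C5' question of phenol chromenylation therefore does not arise, and three skeletal bonds and one ring are formed in one operation from two achiral partners. The forward reaction has to generate 11 under conditions mild enough for 10, add the carbonyl oxygen at C4', and let 13 close before anything else intercepts it.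

Triflate 9 is disconnected at its O–S bond to phenol 8, and 8 at its O–carbamoyl bond to carbamate 7. The carbamate is kept until this point because it is the group that directs the silicon to C3'. A complex hydride is chosen for its removal so that the acetal and the aryl–silicon bond never meet acid.

The C3'–Si bond of 7 is cut to aryllithium 6 and silyl chloride 5. Lithium 6 arises from 4 by deprotonation of the one ring hydrogen that lies between two oxygens. A tertiary carbamate is preferred to an N-monoalkyl one, because the latter would need N-silylation with a silyl triflate and an acidic work-up, both hazardous for the dioxolane.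

Acetal 4 comes from aldehyde 3, and 3 from phenol 1 and carbamoyl chloride 2. Compound 1 already carries the C2' methoxyl, the C4' oxygen and the C1' carbon in the right places, so no substituent has to be introduced on ring B by electrophilic substitution.

## Alternatives that were turned down

Alternative 1: Ring C is cut at O1–C2 and C4–C4a, but at the coumarin oxidation pattern. Ring A then comes from 3-methoxyphenol A1, and C2, C3 and C4 from an activated malonate that carries ring B, bis(2,4,6-trichlorophenyl) 2-(5-methoxy-2,2-dimethyl-2H-chromen-6-yl)propanedioate A2.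
- Forward key step: on heating, A1 is O-acylated by A2, the second aryl ester departs to leave an acylketene, and this acylates ring A para to its methoxyl. The lactone closes as 4-hydroxy-7-methoxy-3-(5-methoxy-2,2-dimethyl-2H-chromen-6-yl)-2H-chromen-2-one A3. O-Alkylation at C4, partial reduction of the lactone and acid-induced loss of water would then move the carbonyl from C2 to C4.
- For: two bonds and ring C form in one operation, ring A comes from the simplest phenol, and the site of C-acylation is fixed by the two oxygens of A1. On the assembly of rings A and C this is as strong as or stronger than the chosen route, which needs four operations from aldehyde to isoflavone and an aromatic substitution on an electron-rich fluoroarene.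
- Against: the hard part is untouched. A2 must already contain the angular chromene with its methoxyl, so the C3'/C5' question is only moved into the synthesis of A2, which also needs a two-carbon homologation and a malonate activation. The condensation runs at temperatures at which a 2H-chromene can open electrocyclically and undergo hydrogen shifts. The carbonyl transposition adds three steps with their own selectivity problems (which oxygen is alkylated, over-reduction).
- Comparison: it is longer overall and spends its key step on the easy ring, whereas the chosen strategy spends it on ring B.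

Alternative 2: Ring B itself is dismantled at C2'–C3', C4'–C5' and C1'–C2'. The precursors are a diazoketone on the finished chromone, (E)-1-diazo-4-(7-methoxy-4-oxo-4H-chromen-3-yl)but-3-en-2-one A4, and an electron-rich alkyne, triisopropyl[(5-methylhex-4-en-1-yn-1-yl)oxy]silane A5.
- Forward key step (Danheiser benzannulation): photochemical Wolff rearrangement of A4 gives a vinylketene, [2+2] addition to A5 gives a vinylcyclobutenone, and 4π opening, 6π closure and tautomerisation give 3-[2-hydroxy-3-(3-methylbut-2-enyl)-4-(triisopropylsilyloxy)phenyl]-7-methoxy-4H-chromen-4-one A6. O-Methylation, desilylation and dehydrogenative cyclisation of the ortho-prenylphenol must follow.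
- For: the substitution pattern of ring B is fixed by connectivity alone, with no aromatic substitution and no aryne site selectivity. On regiochemical certainty it is stronger than the chosen route. The isoflavone core is present from the start, so no late ring C chemistry is needed.
- Against: A4 and A5 each need several steps (homologation and diazo transfer on a base-sensitive chromone; ynolate chemistry). The chromone absorbs in the irradiation window and is itself an electron-poor alkene towards ketene and ynol ether. Ring D is not formed in the key step, so three further steps, one of them an oxidation, remain.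
- Comparison: higher certainty is bought with length, photochemistry and fragile reagents. The chosen route starts with the methoxyl in place and closes ring D in its key step.

Alternative 3: Ring D is built on a non-aromatic ring B, by cutting C3'–C4'' and O1''–C2'' back to cyclohexane-1,3-dione A7 and 10.
- Forward key step: Knoevenagel condensation of C2 of A7 with 10 gives a 1-oxatriene that closes by oxa-6π electrocyclisation to 2,2-dimethyl-7,8-dihydro-2H-chromen-5(6H)-one A8. Enolate formylation at C6 (the future C1'), dehydrogenation to the phenol and O-methylation would follow.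
- For: A7 is symmetric, so there is no regiochemical question at all. The materials are very cheap, no aryne is needed, and the ring B aldehyde equivalent to 15 would be reached in about four steps against seven here. On step economy to that point and on operational simplicity it is stronger.
- Against: A8 is at the wrong oxidation level and lacks both the C1' carbon and the O-methyl group. The condensation is prone to 2:1 adducts of A7 with 10, and A8 is a cross-conjugated dienone in equilibrium with its open form. A dehydrogenation has to be carried out on a dienone carrying a formyl group.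
- Comparison: the chosen strategy keeps ring B aromatic and at the final oxidation level throughout, with all three substituents in place and the methoxyl as control element. It pays for this with a longer precursor synthesis.

Key step: step 6

Remark on the chemistry: compounds 1, 2, 5, 10, 16, 20 and 21 are assumed to be purchasable. Enol ether 18 is expected as an E/Z mixture and 13, 23 and 24 are geometrically mobile, so their SMILES carry no alkene descriptors. Benzoxete 12 is a racemic transient.

## Route

Step 1
Reactants: 1 4-hydroxy-2-methoxybenzaldehyde; 2 N,N-diethylcarbamoyl chloride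
Product: 3 4-formyl-3-methoxyphenyl N,N-diethylcarbamate
Conditions: K2CO3, MeCN, reflux
Reagents that add atoms: none
Why: The phenol para to the formyl group is acidic and its potassium salt is acylated cleanly on oxygen (O-carbamoylation). The tertiary carbamate is chosen because it is the strongest oxygen-based directing group for the later ortho-lithiation and needs no N-protection.

Step 2
Reactants: 3 4-formyl-3-methoxyphenyl N,N-diethylcarbamate
Product: 4 4-(1,3-dioxolan-2-yl)-3-methoxyphenyl N,N-diethylcarbamate
Conditions: HOCH2CH2OH, p-TsOH·H2O (cat.), PhMe, reflux, Dean–Stark trap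
Reagents that add atoms: ethane-1,2-diol, OCCO
Why: Acid-catalysed acetalisation with azeotropic removal of water masks the aldehyde against the alkyllithium of step 3 and the aryne of step 6. The tertiary carbamate is inert under these conditions.

Step 3
Reactants: 4 4-(1,3-dioxolan-2-yl)-3-methoxyphenyl N,N-diethylcarbamate; 5 chlorotrimethylsilane
Product: 7 4-(1,3-dioxolan-2-yl)-3-methoxy-2-(trimethylsilyl)phenyl N,N-diethylcarbamate, via aryllithium 6 (not isolated)
Conditions: s-BuLi, TMEDA, THF, −78 °C; then Me3SiCl, −78 °C → rt
Reagents that add atoms: none
Why: Directed ortho-metalation. The carbamate carbonyl delivers the base, and the ring hydrogen flanked by both oxygens is the most acidic (cooperative 1,3-directing groups), so lithiation should occur between the oxygens to give 6, which 5 traps on carbon. At −78 °C the lithiated carbamate does not undergo anionic ortho-Fries migration and the dioxolane is inert.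

Step 4
Reactants: 7 4-(1,3-dioxolan-2-yl)-3-methoxy-2-(trimethylsilyl)phenyl N,N-diethylcarbamate
Product: 8 4-(1,3-dioxolan-2-yl)-3-methoxy-2-(trimethylsilyl)phenol
Conditions: LiAlH4, THF, 0 → 40 °C; aq. KNaC4H4O6 (potassium sodium tartrate) work-up at pH ≥ 8
Reagents that add atoms: none
Why: Hydride adds to the carbamate carbonyl and the tetrahedral intermediate collapses to the phenoxide (reductive cleavage of an aryl carbamate), leaving the aryl–silicon bond and the acetal untouched. The work-up is kept basic and 8 is used at once, because it is an ortho-silylphenol and a para-hydroxybenzaldehyde acetal, both labile to acid.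

Step 5
Reactants: 8 4-(1,3-dioxolan-2-yl)-3-methoxy-2-(trimethylsilyl)phenol
Product: 9 4-(1,3-dioxolan-2-yl)-3-methoxy-2-(trimethylsilyl)phenyl trifluoromethanesulfonate
Conditions: PhNTf2, DBU, MeCN, rt → 40 °C
Reagents that add atoms: N-phenylbis(trifluoromethanesulfonimide), O=S(=O)(N(c1ccccc1)S(=O)(=O)C(F)(F)F)C(F)(F)F
Why: O-Sulfonylation of the phenoxide with a mild triflyl donor under amine base releases no acid. It should give the ortho-silylaryl triflate, the standard fluoride-triggered aryne precursor.

Step 6
Reactants: 9 4-(1,3-dioxolan-2-yl)-3-methoxy-2-(trimethylsilyl)phenyl trifluoromethanesulfonate; 10 3-methylbut-2-enal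
Product: 14 2-(5-methoxy-2,2-dimethyl-2H-chromen-6-yl)-1,3-dioxolane, via aryne 11 (not isolated), via benzoxete 12 (not isolated), via ortho-quinone methide 13 (not isolated)
Conditions: CsF, MeCN, 50 °C; 10 in excess; 9 added slowly
Reagents that add atoms: none
Why: Fluoride attacks silicon and the aryl anion expels triflate to give aryne 11; the carbonyl oxygen of 10 adds to the aryne carbon C4' remote from the methoxyl, and the aryl anion left on C3' collapses onto the carbonyl carbon C4'', a formal [2+2] addition that closes the four-membered benzoxete 12. Thermal 4π ring opening of 12 breaks its O–C4'' bond and gives ortho-quinone methide 13, a 1-oxatriene, which closes the six-membered pyran by disrotatory oxa-6π electrocyclisation (O1''–C2'') and restores aromaticity. The closest known reaction type is the fluoride-induced annulation of ortho-silylaryl triflates with α,β-unsaturated aldehydes to 2H-chromenes. No stereocentre results: the benzoxete carbon of 12 forms racemic and is planarised on ring opening, and C2'' carries two methyl groups. The step needs site selectivity at the unsymmetrical aryne, which the C2' methoxyl secures because its inductive pull and the angle distortion it causes make C4' the electrophilic terminus and stabilise negative charge on C3'. It needs chemoselectivity for C=O over C=C of 10, secured because the oxygen lone pair starts the addition. It needs the oxatriene geometry with the isobutenyl arm turned towards oxygen, which is reached because the exocyclic alkene of 13 can re-equilibrate through reclosure to 12. Slow addition of 9 to excess 10 keeps the aryne concentration low, so that 13 cyclises before a second aryne can intercept it.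

Step 7
Reactants: 14 2-(5-methoxy-2,2-dimethyl-2H-chromen-6-yl)-1,3-dioxolane
Product: 15 5-methoxy-2,2-dimethyl-2H-chromene-6-carbaldehyde
Conditions: PPTS (cat.), acetone–H2O, rt
Reagents that add atoms: water, O
Why: Acetals of electron-rich benzaldehydes hydrolyse under very mild acid (acetal hydrolysis through a stabilised oxocarbenium ion). The chromene alkene is not protonated to a useful extent under these conditions.

Step 8
Reactants: 15 5-methoxy-2,2-dimethyl-2H-chromene-6-carbaldehyde; 16 (methoxymethyl)triphenylphosphonium chloride
Product: 18 5-methoxy-6-(2-methoxyethenyl)-2,2-dimethyl-2H-chromene (E/Z mixture), via ylide 17 (not isolated)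
Conditions: KOC(CH3)3, THF, 0 °C; then 15, 0 °C → rt
Reagents that add atoms: none
Why: Wittig olefination with the non-stabilised methoxymethylene ylide 17 adds the carbon that becomes C2. The aldehyde cannot enolise, and the alkene geometry is of no consequence because both isomers converge in step 9.

Step 9
Reactants: 18 5-methoxy-6-(2-methoxyethenyl)-2,2-dimethyl-2H-chromene
Product: 19 2-(5-methoxy-2,2-dimethyl-2H-chromen-6-yl)acetaldehyde
Conditions: 2 M HCl, THF, rt
Reagents that add atoms: water, O
Why: Acid-catalysed enol ether hydrolysis (protonation at the aryl-bearing carbon, hydration of the oxocarbenium ion, loss of methanol) gives the arylacetaldehyde. Dilute acid at ambient temperature is chosen so that the chromene alkene survives, and 19 is used crude because arylacetaldehydes self-condense.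

Step 10
Reactants: 19 2-(5-methoxy-2,2-dimethyl-2H-chromen-6-yl)acetaldehyde; 20 morpholine; 21 2-fluoro-4-methoxybenzoyl chloride
Product: 23 1-(2-fluoro-4-methoxyphenyl)-2-(5-methoxy-2,2-dimethyl-2H-chromen-6-yl)-3-(morpholin-4-yl)prop-2-en-1-one, via enamine 22 (not isolated)
Conditions: 20 (1 equiv), 4 Å molecular sieves, CH2Cl2, rt; then Et3N, 21, 0 °C → rt
Reagents that add atoms: none
Why: Condensation with 20 gives the conjugated E-enamine 22, whose nucleophilic carbon (the one bearing ring B, the future C3) is C-acylated by the aroyl chloride (Stork enamine acylation), forming C3–C4. Et3N removes HCl and leaves the push–pull enaminone; 21 has no α-hydrogen, so no ketene pathway competes.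

Step 11
Reactants: 23 1-(2-fluoro-4-methoxyphenyl)-2-(5-methoxy-2,2-dimethyl-2H-chromen-6-yl)-3-(morpholin-4-yl)prop-2-en-1-one
Product: 25 7-methoxy-3-(5-methoxy-2,2-dimethyl-2H-chromen-6-yl)-4H-chromen-4-one, via hydroxymethylene ketone 24 (not isolated)
Conditions: 1 M HCl, THF, rt; then K2CO3, DMF, 80 °C
Reagents that add atoms: water, O
Why: Dilute acid hydrolyses the vinylogous amide to 24, whose enolate oxygen then displaces the fluoride ortho to the ketone by intramolecular SNAr (addition–elimination through a Meisenheimer intermediate, six-membered closure forming O1–C8a). This is the known chromone closure of 1-(2-fluoroaryl)-1,3-dicarbonyl compounds, and the chromene and aryl ethers are inert to K2CO3 in DMF.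

## Compound list

1 | 4-hydroxy-2-methoxybenzaldehyde | COc1cc(O)ccc1C=O | starting material
2 | N,N-diethylcarbamoyl chloride | CCN(CC)C(=O)Cl | starting material
3 | 4-formyl-3-methoxyphenyl N,N-diethylcarbamate | COc1cc(OC(=O)N(CC)CC)ccc1C=O | intermediate
4 | 4-(1,3-dioxolan-2-yl)-3-methoxyphenyl N,N-diethylcarbamate | COc1cc(OC(=O)N(CC)CC)ccc1C1OCCO1 | intermediate
5 | chlorotrimethylsilane | C[Si](C)(C)Cl | starting material
6 | [6-(diethylcarbamoyloxy)-3-(1,3-dioxolan-2-yl)-2-methoxyphenyl]lithium | COc1c([Li])c(OC(=O)N(CC)CC)ccc1C1OCCO1 | intermediate
7 | 4-(1,3-dioxolan-2-yl)-3-methoxy-2-(trimethylsilyl)phenyl N,N-diethylcarbamate | COc1c([Si](C)(C)C)c(OC(=O)N(CC)CC)ccc1C1OCCO1 | intermediate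
8 | 4-(1,3-dioxolan-2-yl)-3-methoxy-2-(trimethylsilyl)phenol | COc1c([Si](C)(C)C)c(O)ccc1C1OCCO1 | intermediate
9 | 4-(1,3-dioxolan-2-yl)-3-methoxy-2-(trimethylsilyl)phenyl trifluoromethanesulfonate | COc1c(C2OCCO2)ccc(OS(=O)(=O)C(F)(F)F)c1[Si](C)(C)C | intermediate
10 | 3-methylbut-2-enal | CC(C)=CC=O | starting material
11 | 2-(2-methoxy-3,4-didehydrophenyl)-1,3-dioxolane (aryne) | COC1=C(C2OCCO2)C=CC#C1 | intermediate
12 | 2-[3-methoxy-2-(2-methylprop-1-en-1-yl)-2H-benzo[b]oxet-4-yl]-1,3-dioxolane (racemic) | COc1c(C2OCCO2)ccc2OC(C=C(C)C)c12 | intermediate
13 | 2-[2-methoxy-3-(3-methylbut-2-en-1-ylidene)-4-oxocyclohexa-1,5-dien-1-yl]-1,3-dioxolane | COC1=C(C2OCCO2)C=CC(=O)C1=CC=C(C)C | intermediate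
14 | 2-(5-methoxy-2,2-dimethyl-2H-chromen-6-yl)-1,3-dioxolane | COc1c(C3OCCO3)ccc2OC(C)(C)C=Cc12 | intermediate
15 | 5-methoxy-2,2-dimethyl-2H-chromene-6-carbaldehyde | COc1c(C=O)ccc2OC(C)(C)C=Cc12 | intermediate
16 | (methoxymethyl)triphenylphosphonium chloride | COC[P+](c1ccccc1)(c1ccccc1)c1ccccc1.[Cl-] | starting material
17 | (methoxymethylidene)triphenylphosphorane | COC=P(c1ccccc1)(c1ccccc1)c1ccccc1 | intermediate
18 | 5-methoxy-6-(2-methoxyethenyl)-2,2-dimethyl-2H-chromene (E/Z mixture) | COC=Cc1ccc2OC(C)(C)C=Cc2c1OC | intermediate
19 | 2-(5-methoxy-2,2-dimethyl-2H-chromen-6-yl)acetaldehyde | COc1c(CC=O)ccc2OC(C)(C)C=Cc12 | intermediate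
20 | morpholine | C1COCCN1 | starting material
21 | 2-fluoro-4-methoxybenzoyl chloride | COc1ccc(C(=O)Cl)c(F)c1 | starting material
22 | 4-[(E)-2-(5-methoxy-2,2-dimethyl-2H-chromen-6-yl)ethenyl]morpholine | COc1c(/C=C/N3CCOCC3)ccc2OC(C)(C)C=Cc12 | intermediate
23 | 1-(2-fluoro-4-methoxyphenyl)-2-(5-methoxy-2,2-dimethyl-2H-chromen-6-yl)-3-(morpholin-4-yl)prop-2-en-1-one | COc1ccc(C(=O)C(=CN2CCOCC2)c2ccc3OC(C)(C)C=Cc3c2OC)c(F)c1 | intermediate
24 | 1-(2-fluoro-4-methoxyphenyl)-3-hydroxy-2-(5-methoxy-2,2-dimethyl-2H-chromen-6-yl)prop-2-en-1-one | COc1ccc(C(=O)C(=CO)c2ccc3OC(C)(C)C=Cc3c2OC)c(F)c1 | intermediate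
25 | 7-methoxy-3-(5-methoxy-2,2-dimethyl-2H-chromen-6-yl)-4H-chromen-4-one | COc1ccc2c(=O)c(-c3ccc4c(c3OC)C=CC(C)(C)O4)coc2c1 | target

## Step count and risks

Total step count: 11. Longest linear sequence: 11 steps (1 → 25); 2, 5, 10, 16, 20 and 21 are purchased.

**Step 6 (key step).** The aryne may be diverted before the carbonyl oxygen reaches it: fluoride can deprotonate 10 to a dienolate that adds through carbon, the allylic methyl groups can enter an ene reaction, and 13 can be captured by a second aryne. Site selectivity could also erode, because the C1' substituent presses on the directing methoxyl. The fallback builds ring D by phenol chromenylation. It sets out from 10, which is condensed (pyridine, 120 °C) with 2,4-dihydroxybenzaldehyde F1. C-Alkylation at the carbon between the two hydroxyls, dehydration and oxa-6π closure through the non-chelated oxygen should give 5-hydroxy-2,2-dimethyl-2H-chromene-6-carbaldehyde F2. O-Methylation (CH3I, K2CO3, DMF) brings the route back at 15. This is shorter, but it relies on the intrinsic preference of the resorcinol aldehyde for the position between the oxygens, the question the aryne route avoids.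

**Step 3.** Deprotonation could occur at C5' (ortho to the carbamate only) if the methoxyl, pushed by the neighbouring acetal, shields C3'. Warming before the quench would trigger carbamoyl migration to carbon. The fallback places the lithium by halogen–lithium exchange at a position fixed by symmetry, and returns at 6.
- 2-Bromobenzene-1,3-diol F3 is formylated (POCl3, DMF; Vilsmeier–Haack) at the only activated position to 3-bromo-2,4-dihydroxybenzaldehyde F4.
- The non-chelated 4-hydroxyl is carbamoylated with 2 (K2CO3, acetone) to 2-bromo-4-formyl-3-hydroxyphenyl N,N-diethylcarbamate F5.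
- The chelated hydroxyl is methylated (CH3I, K2CO3, DMF) to 2-bromo-4-formyl-3-methoxyphenyl N,N-diethylcarbamate F6.
- Acetalisation as in step 2 gives 2-bromo-4-(1,3-dioxolan-2-yl)-3-methoxyphenyl N,N-diethylcarbamate F7.
- n-BuLi in THF at −78 °C then gives 6 by bromine–lithium exchange, and silylation continues as in step 3.

**Step 9.** Hydration or dimerisation of the chromene alkene may compete with the slower hydrolysis of the styryl enol ether, and 19 may be lost by aldol self-condensation or air oxidation. The fallback avoids both acid and the free arylacetaldehyde. It sets out from 15 and returns at 22. 4-[(Diphenylphosphoryl)methyl]morpholine F8 is deprotonated (n-BuLi, THF, −78 °C) and added to 15 to give 2-(diphenylphosphoryl)-1-(5-methoxy-2,2-dimethyl-2H-chromen-6-yl)-2-(morpholin-4-yl)ethan-1-ol F9. Treatment with KH in THF eliminates diphenylphosphinate (Horner–Wittig) and delivers enamine 22 directly.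

**Step 10.** The aldehyde may self-condense before the enamine forms, acylation may occur on nitrogen or on residual amine, and the nucleophilic carbon is shielded by the ortho-methoxylated ring. The fallback forms C3–C4 by carbonyl addition and brings in C2 afterwards. It sets out from 19 and returns at 24.
- 1-Bromo-2-fluoro-4-methoxybenzene F10 is converted (i-PrMgCl·LiCl, THF, −20 °C) into (2-fluoro-4-methoxyphenyl)magnesium chloride F11.
- Addition of F11 to 19 gives 1-(2-fluoro-4-methoxyphenyl)-2-(5-methoxy-2,2-dimethyl-2H-chromen-6-yl)ethan-1-ol F12.
- Dess–Martin oxidation gives 1-(2-fluoro-4-methoxyphenyl)-2-(5-methoxy-2,2-dimethyl-2H-chromen-6-yl)ethan-1-one F13.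
- Condensation with N,N-dimethylformamide dimethyl acetal (PhMe, 90 °C) gives 3-(dimethylamino)-1-(2-fluoro-4-methoxyphenyl)-2-(5-methoxy-2,2-dimethyl-2H-chromen-6-yl)prop-2-en-1-one F14.
- Hydrolysis of F14 with dilute acid gives 24, which is closed as in step 11.

**Step 11.** The fluoride displacement may be slow because the C7 methoxyl, para to the ketone, weakens the activation of the ring. Prolonged base could then cleave the formyl group from 24 by retro-Claisen fragmentation, and hydrolysis of the enaminone may be incomplete. The fallback changes the ring-closing bond from O1–C8a to O1–C2. It sets out from 22 and returns at 25. Enamine 22 is acylated (Et3N, CH2Cl2) with 2-(chlorocarbonyl)-5-methoxyphenyl acetate F15, made from the corresponding salicylic acid, to give 2-[2-(5-methoxy-2,2-dimethyl-2H-chromen-6-yl)-3-(morpholin-4-yl)prop-2-enoyl]-5-methoxyphenyl acetate F16. K2CO3 in MeOH removes the acetate to give 1-(2-hydroxy-4-methoxyphenyl)-2-(5-methoxy-2,2-dimethyl-2H-chromen-6-yl)-3-(morpholin-4-yl)prop-2-en-1-one F17. On warming in AcOH the phenol adds to the enaminone carbon and expels morpholine, giving 25.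

## Further compounds

F1 | step 6 | 2,4-dihydroxybenzaldehyde | O=Cc1ccc(O)cc1O
F2 | step 6 | 5-hydroxy-2,2-dimethyl-2H-chromene-6-carbaldehyde | O=Cc1ccc2OC(C)(C)C=Cc2c1O
F3 | step 3 | 2-bromobenzene-1,3-diol | Oc1cccc(O)c1Br
F4 | step 3 | 3-bromo-2,4-dihydroxybenzaldehyde | O=Cc1ccc(O)c(Br)c1O
F5 | step 3 | 2-bromo-4-formyl-3-hydroxyphenyl N,N-diethylcarbamate | CCN(CC)C(=O)Oc1ccc(C=O)c(O)c1Br
F6 | step 3 | 2-bromo-4-formyl-3-methoxyphenyl N,N-diethylcarbamate | COc1c(C=O)ccc(OC(=O)N(CC)CC)c1Br
F7 | step 3 | 2-bromo-4-(1,3-dioxolan-2-yl)-3-methoxyphenyl N,N-diethylcarbamate | COc1c(C2OCCO2)ccc(OC(=O)N(CC)CC)c1Br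
F8 | step 9 | 4-[(diphenylphosphoryl)methyl]morpholine | O=P(CN1CCOCC1)(c1ccccc1)c1ccccc1
F9 | step 9 | 2-(diphenylphosphoryl)-1-(5-methoxy-2,2-dimethyl-2H-chromen-6-yl)-2-(morpholin-4-yl)ethan-1-ol (diastereomer mixture) | COc1c(C(O)C(N3CCOCC3)P(=O)(c3ccccc3)c3ccccc3)ccc2OC(C)(C)C=Cc12
F10 | step 10 | 1-bromo-2-fluoro-4-methoxybenzene | COc1ccc(Br)c(F)c1
F11 | step 10 | (2-fluoro-4-methoxyphenyl)magnesium chloride | COc1ccc([Mg]Cl)c(F)c1
F12 | step 10 | 1-(2-fluoro-4-methoxyphenyl)-2-(5-methoxy-2,2-dimethyl-2H-chromen-6-yl)ethan-1-ol (racemic) | COc1ccc(C(O)Cc2ccc3OC(C)(C)C=Cc3c2OC)c(F)c1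
F13 | step 10 | 1-(2-fluoro-4-methoxyphenyl)-2-(5-methoxy-2,2-dimethyl-2H-chromen-6-yl)ethan-1-one | COc1ccc(C(=O)Cc2ccc3OC(C)(C)C=Cc3c2OC)c(F)c1
F14 | step 10 | 3-(dimethylamino)-1-(2-fluoro-4-methoxyphenyl)-2-(5-methoxy-2,2-dimethyl-2H-chromen-6-yl)prop-2-en-1-one | COc1ccc(C(=O)C(=CN(C)C)c2ccc3OC(C)(C)C=Cc3c2OC)c(F)c1
F15 | step 11 | 2-(chlorocarbonyl)-5-methoxyphenyl acetate | COc1ccc(C(=O)Cl)c(OC(C)=O)c1
F16 | step 11 | 2-[2-(5-methoxy-2,2-dimethyl-2H-chromen-6-yl)-3-(morpholin-4-yl)prop-2-enoyl]-5-methoxyphenyl acetate | COc1ccc(C(=O)C(=CN2CCOCC2)c2ccc3OC(C)(C)C=Cc3c2OC)c(OC(C)=O)c1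
F17 | step 11 | 1-(2-hydroxy-4-methoxyphenyl)-2-(5-methoxy-2,2-dimethyl-2H-chromen-6-yl)-3-(morpholin-4-yl)prop-2-en-1-one | COc1ccc(C(=O)C(=CN2CCOCC2)c2ccc3OC(C)(C)C=Cc3c2OC)c(O)c1
A1 | alternative 1 | 3-methoxyphenol | COc1cccc(O)c1
A2 | alternative 1 | bis(2,4,6-trichlorophenyl) 2-(5-methoxy-2,2-dimethyl-2H-chromen-6-yl)propanedioate | COc1c(C(C(=O)Oc3c(Cl)cc(Cl)cc3Cl)C(=O)Oc3c(Cl)cc(Cl)cc3Cl)ccc2OC(C)(C)C=Cc12
A3 | alternative 1 | 4-hydroxy-7-methoxy-3-(5-methoxy-2,2-dimethyl-2H-chromen-6-yl)-2H-chromen-2-one | COc1ccc2c(O)c(-c3ccc4OC(C)(C)C=Cc4c3OC)c(=O)oc2c1
A4 | alternative 2 | (E)-1-diazo-4-(7-methoxy-4-oxo-4H-chromen-3-yl)but-3-en-2-one | COc1ccc2c(=O)c(/C=C/C(=O)C=[N+]=[N-])coc2c1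
A5 | alternative 2 | triisopropyl[(5-methylhex-4-en-1-yn-1-yl)oxy]silane | CC(C)=CCC#CO[Si](C(C)C)(C(C)C)C(C)C
A6 | alternative 2 | 3-[2-hydroxy-3-(3-methylbut-2-enyl)-4-(triisopropylsilyloxy)phenyl]-7-methoxy-4H-chromen-4-one | COc1ccc2c(=O)c(-c3ccc(O[Si](C(C)C)(C(C)C)C(C)C)c(CC=C(C)C)c3O)coc2c1
A7 | alternative 3 | cyclohexane-1,3-dione | O=C1CCCC(=O)C1
A8 | alternative 3 | 2,2-dimethyl-7,8-dihydro-2H-chromen-5(6H)-one | CC1(C)C=CC2=C(CCCC2=O)O1
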